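**Retrosynthetic overview**
1. Lappaol A ⇐ removal of two O-benzyl groups and one N–O-masked primary alcohol from the fully assembled trans-dibenzylbutyrolactone.
2. Lactone ring (formed second) ⇐ trans-selective enolate benzylation of an (R)-β-(dihydrobenzofuranylmethyl)-γ-butyrolactone, itself from Stobbe condensation, asymmetric hydrogenation and reduction–lactonisation of a dihydrobenzofuran-5-carbaldehyde.
3. Dihydrobenzofuran ring (formed first): C3–C3a bond ⇐ 5-exo aryl radical cyclisation with TEMPO capture of an o-iodoaryl 1-arylallyl ether, which sets C3 trans to C2.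
4. Key disconnection: the O1–C2 ether bond ⇐ enantioselective iridium-catalysed O-allylation of 5-iodovanillin with a racemic aryl vinyl carbinol; this sets C2, from which C3 is relayed.
5. Carbinol ⇐ O-benzylvanillin + vinylmagnesium bromide.

Assumption: the sense of induction of the two chiral catalysts (steps 2 and 5) is as written; if experiment shows the opposite, the antipodal ligand, equally available, is used.

Abbreviations in names: TMPO = (2,2,6,6-tetramethylpiperidin-1-yl)oxy. Ar* = (2S,3R)-2-[4-(benzyloxy)-3-methoxyphenyl]-7-methoxy-3-(TMPO-methyl)-2,3-dihydro-1-benzofuran-5-yl (2,3-trans). L = (S)-BINOL phosphoramidite of 5H-dibenzo[b,f]azepine (a P,olefin ligand).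

**Route**

Step 1
Reactants: 1 4-(benzyloxy)-3-methoxybenzaldehyde; 2 vinylmagnesium bromide
Product: 3 rac-1-[4-(benzyloxy)-3-methoxyphenyl]prop-2-en-1-ol
Conditions: CH2=CHMgBr (1.2 equiv), THF, 0 °C; aq NH4Cl
Reagents that add atoms: none
Why: Grignard 1,2-addition to a non-enolisable aryl aldehyde; the carbinol is deliberately racemic because step 2 erases this centre through a π-allyl intermediate.

Step 2
Reactants: 3 rac-1-[4-(benzyloxy)-3-methoxyphenyl]prop-2-en-1-ol; 4 4-hydroxy-3-iodo-5-methoxybenzaldehyde (5-iodovanillin)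
Product: 5 4-{[(1S)-1-[4-(benzyloxy)-3-methoxyphenyl]prop-2-en-1-yl]oxy}-3-iodo-5-methoxybenzaldehyde
Conditions: [Ir(cod)Cl]2 (4 mol %), L (16 mol %), Zn(OTf)2 (10 mol %), 3 (2.2 equiv), ClCH2CH2Cl, 25 °C
Reagents that add atoms: none
Why: Proposed new method: iridium-catalysed enantioselective allylic O-arylation of a racemic branched allylic alcohol by an acidic, doubly ortho-substituted phenol; the Ir/(P,olefin) complex ionises the carbinol to a trivalent iridium π-allyl (the phenol, pKa about 7, supplies the proton and Zn(OTf)2 assists loss of water), the aryloxide of the ion pair attacks the aryl-bearing allyl terminus on the ligand-defined face to give the branched (S)-ether, and C-allylation cannot compete because both ortho positions and the para position of 4 are blocked; closest known reaction type: iridium/(P,olefin)-phosphoramidite etherification of racemic branched allylic alcohols with aliphatic alcohols, and iridium-catalysed etherification of cinnamyl carbonates with aryloxides (Tsuji–Trost-type allylic substitution).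

Step 3
Reactants: 5 4-{[(1S)-1-[4-(benzyloxy)-3-methoxyphenyl]prop-2-en-1-yl]oxy}-3-iodo-5-methoxybenzaldehyde
Product: 6 (2S,3R)-2-[4-(benzyloxy)-3-methoxyphenyl]-7-methoxy-3-(TMPO-methyl)-2,3-dihydro-1-benzofuran-5-carbaldehyde
Conditions: Bu3SnH (1.3 equiv, slow addition), TEMPO (4 equiv), toluene, 70 °C
Reagents that add atoms: TEMPO (2,2,6,6-tetramethylpiperidin-1-oxyl), CC1(C)CCCC(C)(C)N1[O]
Why: 5-exo-trig aryl radical cyclisation with TEMPO capture of the primary radical (radical cyclisation/oxyamination); C3 is set trans to the C2 aryl group because the transition state keeps the C2–H bond eclipsed with the vinyl group (minimal allylic strain, Beckwith–Houk model), and cyclisation outruns TEMPO capture of the aryl radical.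

Step 4
Reactants: 6 (2S,3R)-2-[4-(benzyloxy)-3-methoxyphenyl]-7-methoxy-3-(TMPO-methyl)-2,3-dihydro-1-benzofuran-5-carbaldehyde; 7 dimethyl succinate
Product: 8 (3E)-4-Ar*-3-(methoxycarbonyl)but-3-enoic acid
Conditions: NaOMe (2.5 equiv), 7 (1.5 equiv), MeOH, reflux; aq HCl to pH 3
Reagents that add atoms: none
Why: Stobbe condensation; the succinate enolate adds to the aldehyde, the alkoxide closes to a paraconate and base-induced ring opening gives the (E)-half-ester with the free acid on the CH2 arm, while ethers, alkoxyamine and dihydrobenzofuran are inert to methoxide.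

Step 5
Reactants: 8 (3E)-4-Ar*-3-(methoxycarbonyl)but-3-enoic acid
Product: 9 (3R)-4-Ar*-3-(methoxycarbonyl)butanoic acid
Conditions: [Rh(cod)((S,S)-Et-DuPhos)]BF4 (1 mol %), H2 (5 atm), Et3N (1 equiv), MeOH, 25 °C
Reagents that add atoms: none
Why: Rh–bisphosphine asymmetric hydrogenation of an itaconate half-ester (carboxylate-assisted chelation) sets the future lactone C4 centre as R under catalyst control, independent of the remote dihydrobenzofuran centres; aryl benzyl ethers survive homogeneous rhodium.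

Step 6
Reactants: 9 (3R)-4-Ar*-3-(methoxycarbonyl)butanoic acid
Product: 11 (4R)-4-(Ar*-methyl)oxolan-2-one, via hydroxy acid 10 (not isolated)
Conditions: KOH (1 equiv), EtOH; NaBH4/CaCl2 [Ca(BH4)2], EtOH, −10 °C → rt; then 1 M HCl, rt
Reagents that add atoms: none
Why: Chemoselective borohydride reduction of the ester beside the carboxylate salt, then acid-promoted γ-lactonisation; the stereocentre is not touched.

Step 7
Reactants: 12 [4-(benzyloxy)-3-methoxyphenyl]methanol
Product: 13 1-(benzyloxy)-4-(bromomethyl)-2-methoxybenzene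
Conditions: PBr3 (0.4 equiv), Et2O, 0 °C; used crude
Reagents that add atoms: PBr3 (phosphorus tribromide), BrP(Br)Br
Why: Benzylic alcohol-to-bromide conversion by SN2 displacement of the phosphite ester; the labile electron-rich bromide is made fresh.

Step 8
Reactants: 11 (4R)-4-(Ar*-methyl)oxolan-2-one; 13 1-(benzyloxy)-4-(bromomethyl)-2-methoxybenzene
Product: 15 (3R,4R)-3-[4-(benzyloxy)-3-methoxybenzyl]-4-(Ar*-methyl)oxolan-2-one, via lithium enolate 14 (not isolated)
Conditions: LiN(SiMe3)2 (1.1 equiv), THF, −78 °C; 13 (1.2 equiv), DMPU, −78 → −30 °C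
Reagents that add atoms: none
Why: Lactone enolate alkylation; the benzyl bromide approaches anti to the large C4 substituent and gives the trans-(3R,4R) lactone, as is standard for dibenzylbutyrolactone lignans.

Step 9
Reactants: 15 (3R,4R)-3-[4-(benzyloxy)-3-methoxybenzyl]-4-(Ar*-methyl)oxolan-2-one
Product: 16 (3R,4R)-3-[4-(benzyloxy)-3-methoxybenzyl]-4-({(2S,3R)-2-[4-(benzyloxy)-3-methoxyphenyl]-3-(hydroxymethyl)-7-methoxy-2,3-dihydro-1-benzofuran-5-yl}methyl)oxolan-2-one
Conditions: Zn dust, AcOH/THF/H2O (3:1:1), 50 °C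
Reagents that add atoms: none
Why: Reductive N–O cleavage of the alkoxyamine by zinc in acetic acid (dissolving-metal reduction); benzyl ethers, lactone and the O-benzylated dihydrobenzofuran are untouched and no stereocentre is affected.

Step 10
Reactants: 16 (3R,4R)-3-[4-(benzyloxy)-3-methoxybenzyl]-4-({(2S,3R)-2-[4-(benzyloxy)-3-methoxyphenyl]-3-(hydroxymethyl)-7-methoxy-2,3-dihydro-1-benzofuran-5-yl}methyl)oxolan-2-one
Product: 17 lappaol A, (3R,4R)-3-(4-hydroxy-3-methoxybenzyl)-4-{[(2S,3R)-2-(4-hydroxy-3-methoxyphenyl)-3-(hydroxymethyl)-7-methoxy-2,3-dihydro-1-benzofuran-5-yl]methyl}oxolan-2-one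
Conditions: H2 (1 atm), 10 % Pd/C, EtOAc, 25 °C
Reagents that add atoms: none
Why: Catalytic hydrogenolysis of the two aryl benzyl ethers, which at 1 atm in neutral solvent are cleaved much faster than the cyclic benzylic aryl ether of the dihydrobenzofuran; no stereocentre is affected.

**Compound list**
1 | 4-(benzyloxy)-3-methoxybenzaldehyde (O-benzylvanillin) | O=Cc1ccc(OCc2ccccc2)c(OC)c1 | starting material
2 | vinylmagnesium bromide | C=C[Mg]Br | starting material
3 | rac-1-[4-(benzyloxy)-3-methoxyphenyl]prop-2-en-1-ol (racemate) | OC(C=C)c1ccc(OCc2ccccc2)c(OC)c1 | intermediate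
4 | 4-hydroxy-3-iodo-5-methoxybenzaldehyde (5-iodovanillin) | O=Cc1cc(I)c(O)c(OC)c1 | starting material
5 | 4-{[(1S)-1-[4-(benzyloxy)-3-methoxyphenyl]prop-2-en-1-yl]oxy}-3-iodo-5-methoxybenzaldehyde | COc1cc(C=O)cc(I)c1O[C@@H](C=C)c1ccc(OCc2ccccc2)c(OC)c1 | intermediate
6 | (2S,3R)-2-[4-(benzyloxy)-3-methoxyphenyl]-7-methoxy-3-(TMPO-methyl)-2,3-dihydro-1-benzofuran-5-carbaldehyde | O=Cc1cc(OC)c2c(c1)[C@H](CON1C(C)(C)CCCC1(C)C)[C@@H](c1ccc(OCc3ccccc3)c(OC)c1)O2 | intermediate
7 | dimethyl succinate | COC(=O)CCC(=O)OC | starting material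
8 | (3E)-4-Ar*-3-(methoxycarbonyl)but-3-enoic acid | OC(=O)C/C(C(=O)OC)=C\c1cc(OC)c2c(c1)[C@H](CON1C(C)(C)CCCC1(C)C)[C@@H](c1ccc(OCc3ccccc3)c(OC)c1)O2 | intermediate
9 | (3R)-4-Ar*-3-(methoxycarbonyl)butanoic acid | COC(=O)[C@@H](CC(=O)O)Cc1cc(OC)c2c(c1)[C@H](CON1C(C)(C)CCCC1(C)C)[C@@H](c1ccc(OCc3ccccc3)c(OC)c1)O2 | intermediate
10 | (3R)-4-Ar*-3-(hydroxymethyl)butanoic acid (not isolated) | OC[C@@H](CC(=O)O)Cc1cc(OC)c2c(c1)[C@H](CON1C(C)(C)CCCC1(C)C)[C@@H](c1ccc(OCc3ccccc3)c(OC)c1)O2 | intermediate
11 | (4R)-4-(Ar*-methyl)oxolan-2-one | C1C(=O)OC[C@@H]1Cc1cc(OC)c2c(c1)[C@H](CON1C(C)(C)CCCC1(C)C)[C@@H](c1ccc(OCc3ccccc3)c(OC)c1)O2 | intermediate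
12 | [4-(benzyloxy)-3-methoxyphenyl]methanol | OCc1ccc(OCc2ccccc2)c(OC)c1 | starting material
13 | 1-(benzyloxy)-4-(bromomethyl)-2-methoxybenzene | BrCc1ccc(OCc2ccccc2)c(OC)c1 | intermediate
14 | lithium (4R)-4-(Ar*-methyl)-4,5-dihydrofuran-2-olate (not isolated) | C1=C(O[Li])OC[C@@H]1Cc1cc(OC)c2c(c1)[C@H](CON1C(C)(C)CCCC1(C)C)[C@@H](c1ccc(OCc3ccccc3)c(OC)c1)O2 | intermediate
15 | (3R,4R)-3-[4-(benzyloxy)-3-methoxybenzyl]-4-(Ar*-methyl)oxolan-2-one | COc1cc(C[C@H]2C(=O)OC[C@@H]2Cc2cc(OC)c3c(c2)[C@H](CON4C(C)(C)CCCC4(C)C)[C@@H](c2ccc(OCc4ccccc4)c(OC)c2)O3)ccc1OCc1ccccc1 | intermediate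
16 | (3R,4R)-3-[4-(benzyloxy)-3-methoxybenzyl]-4-({(2S,3R)-2-[4-(benzyloxy)-3-methoxyphenyl]-3-(hydroxymethyl)-7-methoxy-2,3-dihydro-1-benzofuran-5-yl}methyl)oxolan-2-one | COc1cc(C[C@H]2C(=O)OC[C@@H]2Cc2cc(OC)c3c(c2)[C@H](CO)[C@@H](c2ccc(OCc4ccccc4)c(OC)c2)O3)ccc1OCc1ccccc1 | intermediate
17 | lappaol A | COc1cc(C[C@H]2C(=O)OC[C@@H]2Cc2cc(OC)c3c(c2)[C@H](CO)[C@@H](c2ccc(O)c(OC)c2)O3)ccc1O | target

**Step count and risks**

Total step count: 10. Longest linear sequence: 9 (steps 1–6 and 8–10; step 7 is a one-step side branch).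

Three steps most likely to fail:

Step 2 (the proposed new O-allylation). The hindered phenol may attack slowly, the carbinol may etherify itself, and the electron-rich allyl system may ionise without the metal and erode the ee. The process may also run as a kinetic resolution, which is why 2.2 equiv of cheap 3 are used. The fallback uses known chemistry, sets out from 1 and 4, and comes back at 5. Horner–Wadsworth–Emmons olefination of 1 with triethyl phosphonoacetate (NaH, THF) gives ethyl (2E)-3-[4-(benzyloxy)-3-methoxyphenyl]prop-2-enoate F1. Reduction with iBu2AlH (CH2Cl2, −78 °C) gives (2E)-3-[4-(benzyloxy)-3-methoxyphenyl]prop-2-en-1-ol F2. ClCO2Me and pyridine give (2E)-3-[4-(benzyloxy)-3-methoxyphenyl]prop-2-en-1-yl methyl carbonate F3. F3 is then coupled with 4, used as its lithium salt (LiN(SiMe3)2), under [Ir(cod)Cl]2 and a BINOL N,N-bis(1-phenylethyl)phosphoramidite in THF at 50 °C. This is the established branched-selective, enantioselective iridium etherification of linear cinnamyl carbonates with aryloxides, working in a basic rather than an acidic manifold.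

Step 3 (radical cyclisation). The 2,3-trans preference of a very fast aryl radical closure may be only moderate, and 1,5-hydrogen transfer from the doubly activated C–H next to oxygen can compete. The fallback replaces kinetic control by thermodynamic control, sets out from 15 (carried forward as the C3-epimer mixture) and comes back at 16. mCPBA (CH2Cl2, 0 °C) oxidises the alkoxyamine nitrogen and the N-oxide fragments by Cope-type elimination to the 3-formyl compound. Catalytic DBU in the same flask equilibrates this to the 2,3-trans aldehyde (3R,4R)-3-[4-(benzyloxy)-3-methoxybenzyl]-4-({(2S,3S)-2-[4-(benzyloxy)-3-methoxyphenyl]-3-formyl-7-methoxy-2,3-dihydro-1-benzofuran-5-yl}methyl)oxolan-2-one F4; the 3S label reflects only a priority change. NaBH4 (MeOH/THF, −20 °C) then reduces the aldehyde beside the lactone to give 16. This also replaces step 9.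

Step 4 (Stobbe condensation). Hot methoxide on the most elaborate aldehyde of the route, together with succinate self-condensation, can give low conversion. The fallback is a Wittig route, sets out from 6 and comes back at 8. Maleic anhydride and PPh3 give (triphenylphosphoranylidene)succinic anhydride F5. Methanol opens it to methyl hydrogen (triphenylphosphoranylidene)succinate F6, Ph3P=C(CO2Me)CH2CO2H. This stabilised ylide olefinates 6 in toluene at 80 °C under neutral conditions and gives the same (E)-half-ester 8.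

Further compounds
F1 | step 2 | ethyl (2E)-3-[4-(benzyloxy)-3-methoxyphenyl]prop-2-enoate | CCOC(=O)/C=C/c1ccc(OCc2ccccc2)c(OC)c1
F2 | step 2 | (2E)-3-[4-(benzyloxy)-3-methoxyphenyl]prop-2-en-1-ol | OC/C=C/c1ccc(OCc2ccccc2)c(OC)c1
F3 | step 2 | (2E)-3-[4-(benzyloxy)-3-methoxyphenyl]prop-2-en-1-yl methyl carbonate | COC(=O)OC/C=C/c1ccc(OCc2ccccc2)c(OC)c1
F4 | step 3 | (3R,4R)-3-[4-(benzyloxy)-3-methoxybenzyl]-4-({(2S,3S)-2-[4-(benzyloxy)-3-methoxyphenyl]-3-formyl-7-methoxy-2,3-dihydro-1-benzofuran-5-yl}methyl)oxolan-2-one (2,3-trans) | COc1cc(C[C@H]2C(=O)OC[C@@H]2Cc2cc(OC)c3c(c2)[C@H](C=O)[C@@H](c2ccc(OCc4ccccc4)c(OC)c2)O3)ccc1OCc1ccccc1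
F5 | step 4 | (triphenylphosphoranylidene)succinic anhydride | O=C1CC(=P(c2ccccc2)(c2ccccc2)c2ccccc2)C(=O)O1
F6 | step 4 | methyl hydrogen (triphenylphosphoranylidene)succinate | COC(=O)C(CC(=O)O)=P(c1ccccc1)(c1ccccc1)c1ccccc1
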